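The numbering is that of eremophilane: ring A is C1-C2-C3-C4-C5-C10 and ring B is C5-C6-C7-C8-C9-C10. The strategy rests on the diene C2=C1-C10=C9, which crosses from ring A into the C8 enone of ring B, and on the cis triad C3-O, C4-Me, C5-Me (C5 quaternary), which lies on the bonds C3-C4 and C5-C10.
A retro-[4+2] across C3-C4 and C5-C10 opens both rings at once. It leads to an acyclic isomer of the target, an (Ra)-1-acyloxy vinylallenyl ketone, whose allene C9=C10=C1 is the only stereochemical element of the future core.
This chain is cut at O-C3 (enol ester from a keto aldehyde and the (6S)-dienoyl chloride), at C7-C8 (vinyllithium plus allenal), at C10-C1 (enantioselective allenation of propargyl alcohol with a three-carbon aldehyde) and at C6-C7 (bromovinyllithium plus tiglyl bromide).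
No ring exists until the last step, in which rings A and B close together.
Key step: step 13

Remark: open-chain intermediates carry eremophilane atom numbers. Compounds with a C8 carbinol are carried as both epimers and written without configuration at C8. The pairing of the (S)-amine with the Ra axis follows the model in step 7 and is to be checked on 17; if it proves reversed, the (R)-amine is used instead.

Step 1
Reactants: 1 (S)-2-methylbutan-1-ol
Product: 2 (S)-2-methylbutanal
Conditions: TEMPO (2,2,6,6-tetramethylpiperidin-1-oxyl, 1 mol %), KBr (10 mol %), aq NaOCl (1.1 equiv, pH 9.5 with NaHCO3), CH2Cl2/H2O, 0 °C; dried CH2Cl2 solution used directly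
Reagents that add atoms: none
Why: Oxoammonium-mediated (TEMPO/hypochlorite) alcohol oxidation is complete within minutes at 0 °C in a buffered two-phase medium and stops at the aldehyde, so the enolisable stereocentre next to the carbonyl group keeps its S configuration.

Step 2
Reactants: 2 (S)-2-methylbutanal; 3 triethyl (E)-4-phosphonocrotonate
Product: 5 ethyl (2E,4E,6S)-6-methylocta-2,4-dienoate, via lithiated phosphonate 4 (not isolated)
Conditions: 3, LiN(SiMe3)2 (1.05 equiv), THF, −78 °C, 30 min; then 2, −78 → 0 °C
Reagents that add atoms: none
Why: Vinylogous Horner–Wadsworth–Emmons olefination: the preformed lithium allyl phosphonate reacts through its alpha carbon, reversible addition and syn elimination favour the new E alkene while the crotonate E alkene is retained, and the absence of free base at low temperature protects the stereocentre of 2, which becomes C6 of the dienoate.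

Step 3
Reactants: 5 ethyl (2E,4E,6S)-6-methylocta-2,4-dienoate
Product: 6 (2E,4E,6S)-6-methylocta-2,4-dienoic acid
Conditions: LiOH·H2O (3 equiv), THF/MeOH/H2O, rt; then 1 M HCl to pH 3
Reagents that add atoms: lithium hydroxide, [Li+].[OH-]
Why: Ester saponification by acyl–oxygen cleavage; the carboxylate formed is not deprotonated further, so neither the E,E diene nor the remote C6 centre is affected.

Step 4
Reactants: 6 (2E,4E,6S)-6-methylocta-2,4-dienoic acid
Product: 7 (2E,4E,6S)-6-methylocta-2,4-dienoyl chloride
Conditions: 1-chloro-N,N,2-trimethylprop-1-en-1-amine (1.1 equiv), CH2Cl2, 0 °C → rt; bulb-to-bulb distillation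
Reagents that add atoms: 1-chloro-N,N,2-trimethylprop-1-en-1-amine (Ghosez reagent), CC(C)=C(Cl)N(C)C
Why: The alpha-chloroenamine (Ghosez reagent) turns the acid into its chloride through an acyloxyiminium chloride without liberating HCl, so the diene is neither isomerised nor hydrochlorinated and the only by-product is a neutral amide.

Step 5
Reactants: 8 (E)-2-methylbut-2-en-1-ol (tiglyl alcohol)
Product: 9 (E)-1-bromo-2-methylbut-2-ene (tiglyl bromide; C4, C5, C6 and both ring methyls)
Conditions: PBr3 (0.4 equiv), Et2O, −10 → 0 °C
Reagents that add atoms: phosphorus tribromide, BrP(Br)Br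
Why: Bromination of a primary allylic alcohol through its phosphite ester proceeds by direct SN2 attack of bromide at low temperature, without allylic transposition and with the E alkene intact.

Step 6
Reactants: 9 tiglyl bromide; 10 1,1-dibromo-2-methylprop-1-ene (C7 and the isopropylidene)
Product: 12 (5E)-3-bromo-2,5-dimethylhepta-2,5-diene, via 1-bromo-2-methylprop-1-enyllithium 11 (not isolated)
Conditions: 10, n-BuLi (1.0 equiv), THF/Et2O/pentane 4:1:1, −110 °C, 15 min; then 9 (1.1 equiv), HMPA (2 equiv), −110 → −78 °C
Reagents that add atoms: none
Why: One bromine–lithium exchange on the 1,1-dibromoalkene gives an alpha-bromovinyllithium that is stable as a carbenoid only near −110 °C and is alkylated there by SN2 attack on the primary carbon of the reactive allylic bromide (C6–C7 bond); the two bromines of 10 are equivalent, so no alkene geometry is at stake at C7, and the tiglyl alkene is a spectator.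

Step 7
Reactants: 13 3-(tert-butyldimethylsilyloxy)propanal (C1 to C3); 14 prop-2-yn-1-ol (C8 to C10); 15 (S)-α,α-diphenylprolinol
Product: 17 (Ra)-6-(tert-butyldimethylsilyloxy)hexa-2,3-dien-1-ol, via propargylic amine 16 (not isolated)
Conditions: CuBr2 (20 mol %), 14 (1.0 equiv), 13 (1.5 equiv), 15 (1.0 equiv), 1,4-dioxane, 130 °C, sealed tube, Ar
Reagents that add atoms: none
Why: Copper-catalysed enantioselective allenation of a terminal alkyne (aldehyde–alkyne–amine coupling, then 1,5-hydride transfer and elimination): the CPh2OH arm of the (S)-amine shields one face of the E iminium ion so that the copper acetylide sets the propargylic carbon C1 of 16 as S, and hydride delivery from the pyrrolidine to C9 on the same side as the departing C1–N bond converts that centre into the Ra axis C9=C10=C1.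

Step 8
Reactants: 17 (Ra)-6-(tert-butyldimethylsilyloxy)hexa-2,3-dien-1-ol
Product: 18 (Ra)-6-(tert-butyldimethylsilyloxy)hexa-2,3-dienal
Conditions: activated MnO2 (15 equiv), CH2Cl2, rt; filtration through Celite
Reagents that add atoms: none
Why: Allenylic alcohols behave like allylic alcohols towards MnO2, and the heterogeneous, neutral oxidation stops at the aldehyde without any base that could deprotonate the allenal, so the Ra axis and the silyl ether are kept.

Step 9
Reactants: 12 (5E)-3-bromo-2,5-dimethylhepta-2,5-diene; 18 (Ra)-allenal
Product: 20 (Ra,9E)-1-(tert-butyldimethylsilyloxy)-9-methyl-7-(propan-2-ylidene)undeca-3,4,9-trien-6-ol (both C8 epimers), via dienyllithium 19 (not isolated)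
Conditions: 12, t-BuLi (2.0 equiv), Et2O, −78 °C, 30 min; then 18 in Et2O, −78 °C; aq NH4Cl
Reagents that add atoms: none
Why: Bromine–lithium exchange with two equivalents of t-BuLi gives the vinyllithium, whose 1,2-addition to the aldehyde at −78 °C (C7–C8 bond) is faster than deprotonation or conjugate attack on the allenal; the new C8 carbinol centre forms without control, which is harmless because step 11 erases it, and the axis is not involved.

Step 10
Reactants: 20 silyl-protected allenyl dienyl carbinol
Product: 21 (Ra,9E)-9-methyl-7-(propan-2-ylidene)undeca-3,4,9-triene-1,6-diol (both C8 epimers)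
Conditions: Bu4NF (1.2 equiv), AcOH (1.2 equiv), THF, 0 °C → rt
Reagents that add atoms: none
Why: Fluoride-induced cleavage of the silyl ether, buffered with acetic acid so that the medium stays close to neutral and neither the unactivated allene nor the acid-labile doubly allylic carbinol is disturbed.

Step 11
Reactants: 21 allenyl diol
Product: 22 (Ra,9E)-9-methyl-6-oxo-7-(propan-2-ylidene)undeca-3,4,9-trienal (allenyl keto aldehyde)
Conditions: Dess–Martin periodinane (2.4 equiv), NaHCO3 (10 equiv), CH2Cl2, 0 °C; cold filtration through Celite/Florisil, used at once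
Reagents that add atoms: none
Why: Dess–Martin oxidation of both alcohols in one operation needs no external base, NaHCO3 takes up the acetic acid released, the two C8 epimers converge on one ketone, and at 0 °C neither Nazarov closure of the allenyl vinyl ketone nor the shift of the beta,gamma-allenyl aldehyde into conjugation should set in.

Step 12
Reactants: 22 allenyl keto aldehyde; 7 (2E,4E,6S)-6-methylocta-2,4-dienoyl chloride
Product: 24 (Ra,1E,9E)-9-methyl-6-oxo-7-(propan-2-ylidene)undeca-1,3,4,9-tetraen-1-yl (2E,4E,6S)-6-methylocta-2,4-dienoate, via potassium dienolate 23 (not isolated)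
Conditions: 22 added to KN(SiMe3)2 (1.0 equiv), THF/toluene, −78 °C, 10 min; then 7 (1.2 equiv), −78 °C; pH 7 phosphate buffer; chromatography on Florisil, Z isomer separated as far as possible
Reagents that add atoms: none
Why: O-acylation of an aldehyde dienolate to a 1-acyloxy diene: C2, flanked by the aldehyde and the allene, is by far the most acidic site, the loosely paired potassium dienolate prefers the extended shape that leads to the E enol ester and reacts with the acid chloride at oxygen, rotation about C1–C10 in the anion would require a vinyl-anion-like geometry and is frozen at −78 °C, and neither the base nor its conjugate amine is nucleophilic enough to add to the allenone and scramble the axis.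

Step 13
Reactants: 24 (Ra)-1-acyloxy vinylallenyl ketone
Product: 25 (3S,4R,5R)-8-oxoeremophila-1,7(11),9-trien-3-yl (2E,4E,6S)-6-methylocta-2,4-dienoate (CNP0215744.1)
Conditions: degassed toluene (0.002 M), 2,6-di-tert-butyl-4-methylphenol (10 mol %), base-washed and silylated glass, 90–110 °C
Reagents that add atoms: none
Why: Concerted suprafacial [4+2] cycloaddition in which the s-cis vinylallene diene C10=C1–C2=C3 adds to the tiglyl alkene C4=C5, making C3–C4 and C5–C10, moving the diene pi bond to C1=C2 and leaving the orthogonal C9=C10 pi bond as a spectator that ends up conjugated with C8=O, so the trienone of 25 appears with no later oxidation. The closest known reaction type is the thermal intramolecular Diels–Alder reaction of vinylallenes tethered through the allene terminus, which accepts unactivated alkenes and converts the axis into ring stereocentres; the acyloxy/acyl substitution of 24 itself is untested, and the reaction counts on discharge of cumulene strain, on congested C5 bonding to a two-coordinate carbon, and on a tether stiffened by sp2 C7 and C8 whose preferred s-cis enone rotamer already turns C6 towards C9. Ring A is the cyclohexene created by the cycloaddition itself, and ring B closes in the same event as a six-membered ring (C5–C6–C7–C8–C9–C10) when the C5–C10 bond joins the two ends of the C6–C7–C8 tether. In the Ra allene C8 projects from one face only of the diene plane, so the alkene reaches C10 from that face alone, which fixes C5 as R; suprafacial addition to the E alkene places the C4 methyl cis to the C5 methyl (4R), and the E enol ester holds the acyloxy group outside, where it pairs with the endo methyls and sets C3 (S) cis to both. Two selectivities are required, facial and exo/endo: the face follows from the axis as described, and with C6 exo the dihedral angle C9–C10···C5–C6 is close to zero as a forming six-membered ring demands, whereas C6 endo would need more than 100 degrees and the reversed regiochemistry would give a bridged skeleton beyond the reach of three tether atoms. High dilution, a radical inhibitor and acid- and base-free glass hold back dimerisation, Nazarov closure and racemisation, no sp3 C–H sits cis on C3 so the usual 1,5-hydrogen shift of vinylallenes has nothing to move, and residual Z enol ester, burdened by an inside acyloxy group, should react far more slowly and be removed afterwards.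

Compound list
1 | (S)-2-methylbutan-1-ol | CC[C@H](C)CO | starting material
2 | (S)-2-methylbutanal | CC[C@H](C)C=O | intermediate
3 | triethyl (E)-4-phosphonocrotonate | CCOC(=O)/C=C/CP(=O)(OCC)OCC | starting material
4 | lithiated phosphonate (lithium salt of the C4 carbanion of 3) | CCOC(=O)/C=C/[CH-]P(=O)(OCC)OCC.[Li+] | intermediate
5 | ethyl (2E,4E,6S)-6-methylocta-2,4-dienoate | CC[C@H](C)/C=C/C=C/C(=O)OCC | intermediate
6 | (2E,4E,6S)-6-methylocta-2,4-dienoic acid | CC[C@H](C)/C=C/C=C/C(=O)O | intermediate
7 | (2E,4E,6S)-6-methylocta-2,4-dienoyl chloride | CC[C@H](C)/C=C/C=C/C(=O)Cl | intermediate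
8 | (E)-2-methylbut-2-en-1-ol (tiglyl alcohol) | C/C=C(\C)CO | starting material
9 | (E)-1-bromo-2-methylbut-2-ene (tiglyl bromide) | C/C=C(\C)CBr | intermediate
10 | 1,1-dibromo-2-methylprop-1-ene | CC(C)=C(Br)Br | starting material
11 | 1-bromo-2-methylprop-1-enyllithium | CC(C)=C(Br)[Li] | intermediate
12 | (5E)-3-bromo-2,5-dimethylhepta-2,5-diene | CC(C)=C(Br)C/C(C)=C/C | intermediate
13 | 3-(tert-butyldimethylsilyloxy)propanal | O=CCCO[Si](C)(C)C(C)(C)C | starting material
14 | prop-2-yn-1-ol (propargyl alcohol) | C#CCO | starting material
15 | (S)-α,α-diphenylprolinol, stoichiometric chiral amine | OC(c1ccccc1)(c1ccccc1)[C@@H]1CCCN1 | starting material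
16 | (4S)-6-(tert-butyldimethylsilyloxy)-4-[(2S)-2-(hydroxydiphenylmethyl)pyrrolidin-1-yl]hex-2-yn-1-ol | OCC#C[C@H](CCO[Si](C)(C)C(C)(C)C)N1CCC[C@H]1C(O)(c1ccccc1)c1ccccc1 | intermediate
17 | (Ra)-6-(tert-butyldimethylsilyloxy)hexa-2,3-dien-1-ol | OCC=[C@]=CCCO[Si](C)(C)C(C)(C)C | intermediate
18 | (Ra)-6-(tert-butyldimethylsilyloxy)hexa-2,3-dienal | O=CC=[C@]=CCCO[Si](C)(C)C(C)(C)C | intermediate
19 | (5E)-2,5-dimethylhepta-2,5-dien-3-yllithium | CC(C)=C([Li])C/C(C)=C/C | intermediate
20 | (Ra,9E)-1-(tert-butyldimethylsilyloxy)-9-methyl-7-(propan-2-ylidene)undeca-3,4,9-trien-6-ol, both C8 epimers | C/C=C(\C)CC(=C(C)C)C(O)C=[C@]=CCCO[Si](C)(C)C(C)(C)C | intermediate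
21 | (Ra,9E)-9-methyl-7-(propan-2-ylidene)undeca-3,4,9-triene-1,6-diol, both C8 epimers | C/C=C(\C)CC(=C(C)C)C(O)C=[C@]=CCCO | intermediate
22 | (Ra,9E)-9-methyl-6-oxo-7-(propan-2-ylidene)undeca-3,4,9-trienal | C/C=C(\C)CC(=C(C)C)C(=O)C=[C@]=CCC=O | intermediate
23 | potassium (E)-dienolate of 22 | C/C=C(\C)CC(=C(C)C)C(=O)C=[C@]=C/C=C/[O-].[K+] | intermediate
24 | (Ra,1E,9E)-9-methyl-6-oxo-7-(propan-2-ylidene)undeca-1,3,4,9-tetraen-1-yl (2E,4E,6S)-6-methylocta-2,4-dienoate | CC[C@H](C)/C=C/C=C/C(=O)O/C=C/C=[C@]=CC(=O)C(=C(C)C)C/C(C)=C/C | intermediate
25 | (3S,4R,5R)-8-oxoeremophila-1,7(11),9-trien-3-yl (2E,4E,6S)-6-methylocta-2,4-dienoate (CNP0215744.1) | CC[C@H](C)/C=C/C=C/C(=O)O[C@H]1C=CC2=CC(=O)C(=C(C)C)C[C@]2(C)[C@H]1C | target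

Total step count: 13.
Longest linear sequence: 7 steps (13 and 14 through steps 7 to 13). The branch from 8 through steps 5, 6 and 9 to 13 is equally long, and the acid chloride branch from 1 takes 6 steps.

Steps most likely to fail

Step 13. Addition to an unactivated trisubstituted alkene may be outrun by thermal decay of the allenyl vinyl ketone (electrocyclic closure, oligomerisation) or by erosion of the axis at the temperature needed.
- The fallback sets out from 24 and returns at 25. The cycloaddition is run at the carbinol oxidation level, where no allenone is present.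
- Luche reduction (NaBH4, CeCl3·7H2O, MeOH/THF, −78 °C) takes the C8 ketone of 24 to the epimeric vinylallenyl carbinols F1. These can be heated much harder (xylene, 140–160 °C).
- The same axis-controlled intramolecular Diels–Alder reaction should then give the bicyclic dienols F2.
- MnO2 (CH2Cl2, rt) oxidises the doubly allylic C8 alcohol and merges both epimers into 25.

Step 12. Several things may go wrong.
- The strong base may also remove the allenic hydrogen at C1, or start the prototropic shift of the allenone into the conjugated dienone, with loss of the axis.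
- The dienolate may add to unreacted 22.
- E/Z control of the enol ester may be poor.

The fallback sets out from 20 and returns at 24. The enol ester is made while C8 is still a protected carbinol, so no allenone meets the base.
- TBSOTf/2,6-lutidine (CH2Cl2, −78 °C) converts 20 into the bis-silyl ether F3.
- HF·pyridine buffered with pyridine (THF, 0 °C) removes only the primary silyl group and gives the primary alcohol F4.
- Buffered Dess–Martin oxidation gives the allenyl aldehyde F5.
- Enolisation with KN(SiMe3)2 and O-acylation with 7, as in step 12, gives the C8-silyloxy enol ester F6.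
- Longer exposure to HF·pyridine (THF, rt) frees the C8 carbinols, which are the compounds F1 of the first fallback.
- Buffered Dess–Martin oxidation then gives 24 under neutral conditions.

Step 7. At 130 °C the iminium/enamine derived from the beta-silyloxy aldehyde may lose silanolate by beta-elimination, and the enantiomeric purity of the axis may erode on prolonged heating.
- The fallback sets out from 13 and returns at 17. The axis is derived from a carbinol centre instead of from the amine.
- The lithium acetylide of 4-methoxybenzyl propargyl ether (n-BuLi, THF, −78 °C) adds to 13 to give the racemic propargylic alcohol F7.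
- Dess–Martin oxidation gives the ynone F8.
- Noyori transfer hydrogenation (RuCl[(R,R)-TsDPEN](p-cymene), i-PrOH, rt) should give the (R)-propargylic alcohol F9.
- The Myers allene synthesis (PPh3, DEAD, 2-nitrobenzenesulfonylhydrazide, THF, −15 °C → rt) proceeds by Mitsunobu inversion followed by suprafacial retro-ene loss of N2. It turns the R centre into the (Ra)-allenyl 4-methoxybenzyl ether F10.
- DDQ (CH2Cl2/pH 7 buffer, 0 °C) then frees 17.

Further compounds
F1 | step 13 | (Ra,1E,9E)-6-hydroxy-9-methyl-7-(propan-2-ylidene)undeca-1,3,4,9-tetraen-1-yl (2E,4E,6S)-6-methylocta-2,4-dienoate, both C8 epimers | CC[C@H](C)/C=C/C=C/C(=O)O/C=C/C=[C@]=CC(O)C(=C(C)C)C/C(C)=C/C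
F2 | step 13 | (3S,4R,5R)-8-hydroxyeremophila-1,7(11),9-trien-3-yl (2E,4E,6S)-6-methylocta-2,4-dienoate, both C8 epimers | CC[C@H](C)/C=C/C=C/C(=O)O[C@H]1C=CC2=CC(O)C(=C(C)C)C[C@]2(C)[C@H]1C
F3 | step 12 | (Ra,9E)-1,6-bis(tert-butyldimethylsilyloxy)-9-methyl-7-(propan-2-ylidene)undeca-3,4,9-triene, both C8 epimers | C/C=C(\C)CC(=C(C)C)C(O[Si](C)(C)C(C)(C)C)C=[C@]=CCCO[Si](C)(C)C(C)(C)C
F4 | step 12 | (Ra,9E)-6-(tert-butyldimethylsilyloxy)-9-methyl-7-(propan-2-ylidene)undeca-3,4,9-trien-1-ol, both C8 epimers | C/C=C(\C)CC(=C(C)C)C(O[Si](C)(C)C(C)(C)C)C=[C@]=CCCO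
F5 | step 12 | (Ra,9E)-6-(tert-butyldimethylsilyloxy)-9-methyl-7-(propan-2-ylidene)undeca-3,4,9-trienal, both C8 epimers | C/C=C(\C)CC(=C(C)C)C(O[Si](C)(C)C(C)(C)C)C=[C@]=CCC=O
F6 | step 12 | (Ra,1E,9E)-6-(tert-butyldimethylsilyloxy)-9-methyl-7-(propan-2-ylidene)undeca-1,3,4,9-tetraen-1-yl (2E,4E,6S)-6-methylocta-2,4-dienoate, both C8 epimers | CC[C@H](C)/C=C/C=C/C(=O)O/C=C/C=[C@]=CC(O[Si](C)(C)C(C)(C)C)C(=C(C)C)C/C(C)=C/C
F7 | step 7 | racemic 1-(tert-butyldimethylsilyloxy)-6-(4-methoxybenzyloxy)hex-4-yn-3-ol | COc1ccc(COCC#CC(O)CCO[Si](C)(C)C(C)(C)C)cc1
F8 | step 7 | 1-(tert-butyldimethylsilyloxy)-6-(4-methoxybenzyloxy)hex-4-yn-3-one | COc1ccc(COCC#CC(=O)CCO[Si](C)(C)C(C)(C)C)cc1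
F9 | step 7 | (R)-1-(tert-butyldimethylsilyloxy)-6-(4-methoxybenzyloxy)hex-4-yn-3-ol | COc1ccc(COCC#C[C@H](O)CCO[Si](C)(C)C(C)(C)C)cc1
F10 | step 7 | (Ra)-6-(tert-butyldimethylsilyloxy)hexa-2,3-dien-1-yl 4-methoxybenzyl ether | COc1ccc(COCC=[C@]=CCCO[Si](C)(C)C(C)(C)C)cc1
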